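**Plan**

- Retrosynthesis (ring atoms O1, O2, C3–C6; chain C7–C14): cut C2–C3 (acetate arm added to a cyclic peroxy-acetal), then C4–C5 and O2–C3 of the 1,2-dioxane (propanal plus an α-peroxy aldehyde), then O1–C6 and C5–C6 (epoxide from a methyl ketone), then C8–C9 and C12–C13 (two alkenylboron conjugate additions).
- Forward: the C7–C14 chain is joined first (steps 1–4), C6 is made a tertiary hydroperoxide (steps 5–8), the dioxane ring closes in one pot (step 9), the helper hydroxyl on C5 is removed (steps 10–11), and the C1–C2 arm is added last (steps 12–13).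
- Enabling feature: C3 bears ring oxygen O2 and lies β to the carboxyl carbon, so it is an aldehyde carbon in disguise, and C4 with its methyl group is the α-carbon of propanal. C5 adjoins the fully substituted peroxy carbon C6, so a C5 aldehyde cannot enolise and is a pure aldol acceptor. The OOH on C6 then closes the six-membered O1–O2–C3–C4–C5–C6 ring onto C3.
- Stereochemistry: C12 and C8 come from rhodium/BINAP catalysis. C6 comes from a catalytic asymmetric Corey–Chaykovsky epoxidation followed by perhydrolysis with inversion. C4 comes from L-proline. C3 is relayed from C4 and C6 by axial attack on the ring peroxycarbenium ion.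

Key step: step 9

Assumption: the facial sense of the three chiral metal catalysts (steps 1, 4, 5) is taken from the accepted models for simple (E)-enoates, (E)-enones and methyl ketones; should one act in the opposite sense, its enantiomer is used.

Convention: ring locants follow the target (O1, O2, C3 with the acetate arm, C4, C5, C6); "dienyl" stands for the (2R,3E,6S,7E)-2,6-dimethyl-8-phenylocta-3,7-dien-1-yl chain on C6.

**Route**

Step 1
Reactants: 1 isopropyl (E)-but-2-enoate; 2 (E)-2-phenylvinylboronic acid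
Product: 3 isopropyl (3S,4E)-3-methyl-5-phenylpent-4-enoate
Conditions: Rh(acac)(C2H4)2 (3 mol%), (R)-BINAP, dioxane/H2O 10:1, 100 °C
Reagents that add atoms: none
Why: Rhodium/BINAP-catalysed conjugate addition of an alkenylboronic acid to an (E)-enoate (Hayashi–Miyaura reaction); the ligand fixes the β-face and (R)-BINAP should give 3S (C12 of the target), helped by the bulky isopropyl ester.

Step 2
Reactants: 3 isopropyl (3S,4E)-3-methyl-5-phenylpent-4-enoate
Product: 4 (3S,4E)-3-methyl-5-phenylpent-4-enal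
Conditions: i-Bu2AlH (1.1 equiv), CH2Cl2, −78 °C; Rochelle salt work-up
Reagents that add atoms: none
Why: Partial ester reduction through the aluminium hemiacetal that is stable at −78 °C; the stereocenter is β to the carbonyl and cannot epimerise.

Step 3
Reactants: 4 (3S,4E)-3-methyl-5-phenylpent-4-enal; 5 bis(4,4,5,5-tetramethyl-1,3,2-dioxaborolan-2-yl)methane
Product: 6 2-[(1E,4S,5E)-4-methyl-6-phenylhexa-1,5-dien-1-yl]-4,4,5,5-tetramethyl-1,3,2-dioxaborolane
Conditions: lithium 2,2,6,6-tetramethylpiperidide, THF, 0 °C; then 4, −78 °C to rt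
Reagents that add atoms: none
Why: Boron-Wittig olefination: the α-diboryl carbanion adds to the aldehyde and syn-eliminates a boron–oxygen unit, which should give the (E)-alkenyl boronate.

Step 4
Reactants: 6 2-[(1E,4S,5E)-4-methyl-6-phenylhexa-1,5-dien-1-yl]-4,4,5,5-tetramethyl-1,3,2-dioxaborolane; 7 (E)-pent-3-en-2-one
Product: 8 (4R,5E,8S,9E)-4,8-dimethyl-10-phenyldeca-5,9-dien-2-one
Conditions: Rh(acac)(C2H4)2 (3 mol%), (S)-BINAP, aq. KOH (0.3 equiv), dioxane/H2O, 60 °C
Reagents that add atoms: none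
Why: Second Hayashi–Miyaura addition, now of the alkenyl boronate to an (E)-enone; (S)-BINAP should give 4R (C8 of the target) under catalyst control, the remote C12 center having no say.

Step 5
Reactants: 8 (4R,5E,8S,9E)-4,8-dimethyl-10-phenyldeca-5,9-dien-2-one
Product: 9 (2S)-2-dienyl-2-methyloxirane, i.e. (2S)-2-[(2R,3E,6S,7E)-2,6-dimethyl-8-phenylocta-3,7-dien-1-yl]-2-methyloxirane
Conditions: Me3S(O)I, NaH; LaLi3[(S)-binaphthoxide]3 (5 mol%), tris(2,4,6-trimethoxyphenyl)phosphine oxide (5 mol%), 5 Å MS, THF, rt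
Reagents that add atoms: trimethylsulfoxonium iodide (C[S+](C)(C)=O.[I-])
Why: Catalytic asymmetric Corey–Chaykovsky epoxidation of a methyl ketone; the lanthanum/lithium binaphthoxide binds ketone and ylide and selects the carbonyl face to give the 2S epoxide, and the isolated alkenes do not react with the ylide.

Step 6
Reactants: 9 (2S)-2-dienyl-2-methyloxirane
Product: 10 (2R,4R,5E,8S,9E)-2-hydroperoxy-2,4,8-trimethyl-10-phenyldeca-5,9-dien-1-ol
Conditions: anhydrous H2O2 in Et2O, H3PMo12O40 (cat.), rt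
Reagents that add atoms: hydrogen peroxide (OO)
Why: Molybdenum-catalysed perhydrolysis opens the 2,2-disubstituted epoxide at the tertiary carbon in a borderline SN2 manner with inversion, so the 2S epoxide should give the 2R tertiary hydroperoxide (C6 of the target) and leave C5 as a primary alcohol.

Step 7
Reactants: 10 (2R,4R,5E,8S,9E)-2-hydroperoxy-2,4,8-trimethyl-10-phenyldeca-5,9-dien-1-ol
Product: 11 (2R,4R,5E,8S,9E)-2,4,8-trimethyl-10-phenyl-2-[(triethylsilyl)peroxy]deca-5,9-dien-1-ol
Conditions: Et3SiCl (1.0 equiv), Et3N, CH2Cl2, −78 °C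
Reagents that add atoms: chlorotriethylsilane (CC[Si](CC)(CC)Cl)
Why: Chemoselective O-silylation: the hydroperoxide is about four pKa units more acidic than the primary alcohol and its anion is an α-effect nucleophile, so one equivalent of silyl chloride at low temperature should cap only the OOH group.

Step 8
Reactants: 11 (2R,4R,5E,8S,9E)-2,4,8-trimethyl-10-phenyl-2-[(triethylsilyl)peroxy]deca-5,9-dien-1-ol
Product: 12 (2R,4R,5E,8S,9E)-2,4,8-trimethyl-10-phenyl-2-[(triethylsilyl)peroxy]deca-5,9-dienal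
Conditions: Dess–Martin periodinane, CH2Cl2, 0 °C
Reagents that add atoms: none
Why: Dess–Martin oxidation of the primary alcohol under near-neutral conditions that spare the silyl peroxide and the alkenes; the aldehyde has no α-hydrogen and cannot epimerise.

Step 9
Reactants: 12 (2R,4R,5E,8S,9E)-2,4,8-trimethyl-10-phenyl-2-[(triethylsilyl)peroxy]deca-5,9-dienal; 13 propanal
Product: 16 (3R,4S,5R,6R)-6-dienyl-3-methoxy-4,6-dimethyl-1,2-dioxan-5-ol, via silylperoxy aldol 14 (not isolated), via hemiperacetal 15 (not isolated)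
Conditions: L-proline (20 mol%), DMF, 4 °C, 13 added over 24 h; excess 13 evaporated; then MeOH, camphorsulfonic acid (10 mol%), rt
Reagents that add atoms: methanol (CO)
Why: L-Proline and 13 form the (E)-enamine, which adds to the non-enolisable, α-oxygen-activated aldehyde 12 through the carboxylic-acid-hydrogen-bonded chair transition state (C4–C5 bond, aldol 14); acid methanolysis then removes the silyl group and the freed C6–OOH adds to the C3 aldehyde (O2–C3 bond) to give hemiperacetal 15, which is fixed as methyl acetal 16. The closest known reaction types are the proline-catalysed direct cross-aldol of propanal with α-branched or α-oxygenated aldehydes and the acid-catalysed cyclisation of γ-hydroperoxy carbonyl compounds to 3-alkoxy-1,2-dioxanes. The 1,2-dioxane ring closes by a reversible 6-exo-trig addition of the hydroperoxide oxygen to the carbonyl group. C4 is set by the catalyst (enamine face fixed by L-proline, 4S whatever the acceptor), while C5 (anti expected) and the anomeric C3 (axial OMe expected) are erased in steps 11 and 12, so their ratios do not matter. The step needs cross-aldol over self-aldol, secured by the missing α-hydrogen of 12 and slow addition of 13, and six-membered peroxy-acetal formation over 1,2,4-trioxane formation with residual aldehyde, secured by removing excess 13 before the acid and by the intramolecular ring closure.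

Step 10
Reactants: 16 (3R,4S,5R,6R)-6-dienyl-3-methoxy-4,6-dimethyl-1,2-dioxan-5-ol
Product: 17 O-[(3R,4S,5R,6R)-6-dienyl-3-methoxy-4,6-dimethyl-1,2-dioxan-5-yl] O-phenyl carbonothioate
Conditions: PhOC(S)Cl, pyridine, DMAP (cat.), CH2Cl2, rt
Reagents that add atoms: O-phenyl chlorothionoformate (S=C(Cl)Oc1ccccc1)
Why: Thioacylation of the secondary C5 alcohol to the radical precursor under weakly basic conditions that should not trigger Kornblum–DeLaMare cleavage at C3–H.

Step 11
Reactants: 17 O-[(3R,4S,5R,6R)-6-dienyl-3-methoxy-4,6-dimethyl-1,2-dioxan-5-yl] O-phenyl carbonothioate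
Product: 18 (3R,4S,6R)-6-dienyl-3-methoxy-4,6-dimethyl-1,2-dioxane
Conditions: n-Bu3SnH, Et3B/air (cat.), toluene, rt
Reagents that add atoms: none
Why: Barton–McCombie deoxygenation: the ring C5 radical should be quenched by Sn–H faster than it attacks the O–O bond, because the collinear C5···O1–O2 geometry needed for substitution at O1 cannot be reached inside the six-membered ring.

Step 12
Reactants: 18 (3R,4S,6R)-6-dienyl-3-methoxy-4,6-dimethyl-1,2-dioxane; 19 tert-butyl[(1-methoxyethenyl)oxy]dimethylsilane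
Product: 20 methyl 2-[(3S,4S,6R)-6-dienyl-4,6-dimethyl-1,2-dioxan-3-yl]acetate
Conditions: Me3SiOTf (0.2 equiv), CH2Cl2, −78 °C
Reagents that add atoms: none
Why: Mukaiyama-type addition of a silyl ketene acetal to the peroxycarbenium ion formed by loss of methoxide; in the half-chair with the C4 methyl and the C6 chain pseudoequatorial, attack along the axial trajectory that leads to the chair should place the acetate arm axial and cis to the C4 methyl (3S).

Step 13
Reactants: 20 methyl 2-[(3S,4S,6R)-6-dienyl-4,6-dimethyl-1,2-dioxan-3-yl]acetate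
Product: 21 2-[(3S,4S,6R)-6-[(2R,3E,6S,7E)-2,6-dimethyl-8-phenylocta-3,7-dien-1-yl]-4,6-dimethyl-1,2-dioxan-3-yl]acetic acid
Conditions: LiOH, THF/H2O, 0 °C; then aq. HCl to pH 3
Reagents that add atoms: lithium hydroxide ([Li+].[OH-])
Why: Mild saponification; the dialkyl peroxide should tolerate cold aqueous hydroxide and no stereocenter is touched.

**Compound list**

1 | isopropyl (E)-but-2-enoate | C/C=C/C(=O)OC(C)C | starting material
2 | (E)-2-phenylvinylboronic acid | OB(O)/C=C/c1ccccc1 | starting material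
3 | isopropyl (3S,4E)-3-methyl-5-phenylpent-4-enoate | C[C@H](/C=C/c1ccccc1)CC(=O)OC(C)C | intermediate
4 | (3S,4E)-3-methyl-5-phenylpent-4-enal | C[C@H](/C=C/c1ccccc1)CC=O | intermediate
5 | bis(4,4,5,5-tetramethyl-1,3,2-dioxaborolan-2-yl)methane | CC1(C)OB(CB2OC(C)(C)C(C)(C)O2)OC1(C)C | starting material
6 | 2-[(1E,4S,5E)-4-methyl-6-phenylhexa-1,5-dien-1-yl]-4,4,5,5-tetramethyl-1,3,2-dioxaborolane | C[C@H](/C=C/c1ccccc1)C/C=C/B1OC(C)(C)C(C)(C)O1 | intermediate
7 | (E)-pent-3-en-2-one | C/C=C/C(C)=O | starting material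
8 | (4R,5E,8S,9E)-4,8-dimethyl-10-phenyldeca-5,9-dien-2-one | C[C@H](/C=C/c1ccccc1)C/C=C/[C@H](C)CC(C)=O | intermediate
9 | (2S)-2-[(2R,3E,6S,7E)-2,6-dimethyl-8-phenylocta-3,7-dien-1-yl]-2-methyloxirane | C[C@H](/C=C/c1ccccc1)C/C=C/[C@H](C)C[C@@]1(C)CO1 | intermediate
10 | (2R,4R,5E,8S,9E)-2-hydroperoxy-2,4,8-trimethyl-10-phenyldeca-5,9-dien-1-ol | C[C@H](/C=C/c1ccccc1)C/C=C/[C@H](C)C[C@](OO)(C)CO | intermediate
11 | (2R,4R,5E,8S,9E)-2,4,8-trimethyl-10-phenyl-2-[(triethylsilyl)peroxy]deca-5,9-dien-1-ol | C[C@H](/C=C/c1ccccc1)C/C=C/[C@H](C)C[C@](OO[Si](CC)(CC)CC)(C)CO | intermediate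
12 | (2R,4R,5E,8S,9E)-2,4,8-trimethyl-10-phenyl-2-[(triethylsilyl)peroxy]deca-5,9-dienal | C[C@H](/C=C/c1ccccc1)C/C=C/[C@H](C)C[C@](OO[Si](CC)(CC)CC)(C)C=O | intermediate
13 | propanal | CCC=O | starting material
14 | (2S,3R,4R,6R,7E,10S,11E)-3-hydroxy-2,4,6,10-tetramethyl-12-phenyl-4-[(triethylsilyl)peroxy]dodeca-7,11-dienal | C[C@H](/C=C/c1ccccc1)C/C=C/[C@H](C)C[C@](OO[Si](CC)(CC)CC)(C)[C@H](O)[C@H](C)C=O | intermediate
15 | (3R,4S,5R,6R)-6-[(2R,3E,6S,7E)-2,6-dimethyl-8-phenylocta-3,7-dien-1-yl]-4,6-dimethyl-1,2-dioxane-3,5-diol | C[C@H](/C=C/c1ccccc1)C/C=C/[C@H](C)C[C@]1(C)[C@H](O)[C@H](C)[C@H](O)OO1 | intermediate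
16 | (3R,4S,5R,6R)-6-[(2R,3E,6S,7E)-2,6-dimethyl-8-phenylocta-3,7-dien-1-yl]-3-methoxy-4,6-dimethyl-1,2-dioxan-5-ol | C[C@H](/C=C/c1ccccc1)C/C=C/[C@H](C)C[C@]1(C)[C@H](O)[C@H](C)[C@H](OC)OO1 | intermediate
17 | O-[(3R,4S,5R,6R)-6-[(2R,3E,6S,7E)-2,6-dimethyl-8-phenylocta-3,7-dien-1-yl]-3-methoxy-4,6-dimethyl-1,2-dioxan-5-yl] O-phenyl carbonothioate | C[C@H](/C=C/c1ccccc1)C/C=C/[C@H](C)C[C@]1(C)[C@H](OC(=S)Oc2ccccc2)[C@H](C)[C@H](OC)OO1 | intermediate
18 | (3R,4S,6R)-6-[(2R,3E,6S,7E)-2,6-dimethyl-8-phenylocta-3,7-dien-1-yl]-3-methoxy-4,6-dimethyl-1,2-dioxane | C[C@H](/C=C/c1ccccc1)C/C=C/[C@H](C)C[C@]1(C)C[C@H](C)[C@H](OC)OO1 | intermediate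
19 | tert-butyl[(1-methoxyethenyl)oxy]dimethylsilane | C=C(OC)O[Si](C)(C)C(C)(C)C | starting material
20 | methyl 2-[(3S,4S,6R)-6-[(2R,3E,6S,7E)-2,6-dimethyl-8-phenylocta-3,7-dien-1-yl]-4,6-dimethyl-1,2-dioxan-3-yl]acetate | C[C@H](/C=C/c1ccccc1)C/C=C/[C@H](C)C[C@]1(C)C[C@H](C)[C@H](CC(=O)OC)OO1 | intermediate
21 | 2-[(3S,4S,6R)-6-[(2R,3E,6S,7E)-2,6-dimethyl-8-phenylocta-3,7-dien-1-yl]-4,6-dimethyl-1,2-dioxan-3-yl]acetic acid | C[C@H](/C=C/c1ccccc1)C/C=C/[C@H](C)C[C@]1(C)C[C@H](C)[C@H](CC(=O)O)OO1 | target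

**Count**

Total step count: 13. Longest linear sequence: 13 steps (1 and 2 to 21).

**Steps most likely to fail**

Step 11. The chain carriers may attack the O–O bond, the C5 radical may open the ring by loss of the C6–O1 bond, or the hindered C5 hydroxyl may resist thioacylation in step 10. The fallback never puts oxygen on C5. It sets out from 11, which is converted with Tf2O and 2,6-lutidine (CH2Cl2, −78 °C) into the primary triflate (2R,4R,5E,8S,9E)-2,4,8-trimethyl-10-phenyl-2-[(triethylsilyl)peroxy]deca-5,9-dien-1-yl trifluoromethanesulfonate F3. This alkylates the lithium azaenolate of the propanal SAMP-hydrazone F1 (prepared as described below; LiN(i-Pr)2, THF, −100 to −78 °C), the auxiliary setting C4, to give the SAMP-hydrazone of (2S,4R,6R,7E,10S,11E)-2,4,6,10-tetramethyl-12-phenyl-4-[(triethylsilyl)peroxy]dodeca-7,11-dienal F4. Two-phase aqueous oxalic acid, then MeOH with camphorsulfonic acid, should free the aldehyde and the hydroperoxide and close the ring, coming back to the route at 18.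

Step 9. The enamine may fail to add to the hindered, fully substituted aldehyde so that self-aldol of propanal consumes the donor, or the silyl peroxide may be lost early and the free α-hydroperoxy aldehyde may fragment. The fallback replaces enamine catalysis by a preformed chiral azaenolate. It sets out from 12. Propanal 13 is condensed with (S)-1-amino-2-(methoxymethyl)pyrrolidine to the hydrazone (E)-N-[(2S)-2-(methoxymethyl)pyrrolidin-1-yl]propan-1-imine F1. F1 is deprotonated with LiN(i-Pr)2 (THF, −78 °C) and added to 12 at −100 °C to give the SAMP-hydrazone of aldol 14, F2. Aqueous oxalic acid, then MeOH with camphorsulfonic acid, should cleave the hydrazone and the silyl group and close the ring, coming back at 16; the C5 configuration is of no consequence because step 11 removes it.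

Step 12. The silyl ketene acetal may add to the peroxycarbenium ion with poor facial selectivity (equatorial attack giving the C3 epimer), or the Lewis acid may trigger heterolysis of the O–O bond (Hock-type fragmentation). The fallback closes the C3–O2 bond again by conjugate addition. It sets out from 18, which is hydrolysed with aqueous acid in THF to the hemiperacetal (3R,4S,6R)-6-dienyl-4,6-dimethyl-1,2-dioxan-3-ol F5, in equilibrium with its open hydroperoxy aldehyde. Wittig reaction with Ph3P=CHCO2Me should give methyl (2E,4S,6R,8R,9E,12S,13E)-6-hydroperoxy-4,6,8,12-tetramethyl-14-phenyltetradeca-2,9,13-trienoate F6. Amine-mediated intramolecular oxa-Michael addition (Et2NH, CF3CH2OH) closes the ring and comes back at 20, the C3 epimer being removed by chromatography.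

**Further compounds**

F1 | step 9 | (E)-N-[(2S)-2-(methoxymethyl)pyrrolidin-1-yl]propan-1-imine (propanal SAMP-hydrazone) | CC/C=N/N1CCC[C@H]1COC
F2 | step 9 | SAMP-hydrazone of (2S,3R,4R,6R,7E,10S,11E)-3-hydroxy-2,4,6,10-tetramethyl-12-phenyl-4-[(triethylsilyl)peroxy]dodeca-7,11-dienal | C[C@H](/C=C/c1ccccc1)C/C=C/[C@H](C)C[C@](OO[Si](CC)(CC)CC)(C)[C@H](O)[C@H](C)/C=N/N1CCC[C@H]1COC
F3 | step 11 | (2R,4R,5E,8S,9E)-2,4,8-trimethyl-10-phenyl-2-[(triethylsilyl)peroxy]deca-5,9-dien-1-yl trifluoromethanesulfonate | C[C@H](/C=C/c1ccccc1)C/C=C/[C@H](C)C[C@](OO[Si](CC)(CC)CC)(C)COS(=O)(=O)C(F)(F)F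
F4 | step 11 | SAMP-hydrazone of (2S,4R,6R,7E,10S,11E)-2,4,6,10-tetramethyl-12-phenyl-4-[(triethylsilyl)peroxy]dodeca-7,11-dienal | C[C@H](/C=C/c1ccccc1)C/C=C/[C@H](C)C[C@](OO[Si](CC)(CC)CC)(C)C[C@H](C)/C=N/N1CCC[C@H]1COC
F5 | step 12 | (3R,4S,6R)-6-[(2R,3E,6S,7E)-2,6-dimethyl-8-phenylocta-3,7-dien-1-yl]-4,6-dimethyl-1,2-dioxan-3-ol | C[C@H](/C=C/c1ccccc1)C/C=C/[C@H](C)C[C@]1(C)C[C@H](C)[C@H](O)OO1
F6 | step 12 | methyl (2E,4S,6R,8R,9E,12S,13E)-6-hydroperoxy-4,6,8,12-tetramethyl-14-phenyltetradeca-2,9,13-trienoate | C[C@H](/C=C/c1ccccc1)C/C=C/[C@H](C)C[C@](OO)(C)C[C@H](C)/C=C/C(=O)OC
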